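The readings were generated by integration for an exercise, noise included.

The north-east run, at 0.30 M of substrate, and the east run, at 0.56 M, kept nearly the same percentages, with 54.4% and 54.5% of substrate left at 60.0 min. The summer flask lies between them in charge, so I took their curves for it as well.

| flask | substrate | reagent | free catalyst | second catalyst | remark | time |
|---|---|---|---|---|---|---|
| north-east | 0.30 M | 0.32 M (in portions, 3) | 0.80 mM | 20 mM | run made earlier; portions every 25 min |  |
| east | 0.56 M | 0.32 M (in portions, 3) | 0.80 mM | 20 mM | run made earlier; portions every 25 min |  |
| summer | 0.40 M | 0.320 M (in portions, 3) | 0.80 mM | 20 mM | the portions of reagent follow each other after 25 min, the first at the start | 80 min |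
| winter | 0.25 M | 0.320 M | 0.80 mM | 20 mM | everything together at the start | 300 min |

- north-east (time / min: target / %, substrate / %): 3.00: 0, 96.8; 8.00: 0.6, 91.6; 15.0: 2.0, 85.3; 25.0: 3.2, 78.0; 30.0: 3.6, 73.4; 40.0: 6.6, 67.2; 60.0: 17.4, 54.4
- east (time / min: target / %, substrate / %): 8.00: 0.2, 91.3; 15.0: 1.3, 86.4; 25.0: 2.1, 77.9; 30.0: 4.6, 74.4; 40.0: 7.4, 67.0; 50.0: 10.8, 60.4; 60.0: 15.9, 54.5

(readings scatter by 0.5 percentage points)

- the numbers in the tables scatter by 0.5 percentage points (one standard deviation)
- a reading or a percentage of target counts all its forms, free or not

- which of the two ends with the higher amount of target, in percent of the substrate charged ("neither" if they lie within 2 percentage points) (summer / winter / neither)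
- target at the end, in percent of the substrate charged, summer
- target at the end, in percent of the substrate charged, winter

The substrate fell by a steady fraction per minute, k = 0.0101 min⁻¹, with no break at the portions. Target lagged, and I called the gap between substrate lost and target found the pool; it read 28.9% at 60.0 min. Between 40.0 min and 60.0 min, target gained per minute over the mean pool read 0.0199 min⁻¹ in the north-east run and 0.0154 min⁻¹ in the east run. I carried their mean, 0.0176 min⁻¹, as k_L, the pass-on constant: target gained per minute for each unit of pool.

The ladder of times ran upward. Portions came every 25 min, the pool passed on half its content in 39.3 min, which is slower, and the substrate halved in 68.4 min, slower again. Summer therefore ended after 1.17 substrate half-lives, with the pool still full, and winter after 4.38, with the pool trailing the substrate down.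

For summer I reckoned substrate at 44.5%. Holding the pool from 60.0 min gave target 26.8% and left a pool of 28.7%. Putting the mean pool back gave 26.8%. For winter I reckoned substrate at 4.79%, a trailing pool of k/(k_L − k) times that, 6.47%, and so target 88.7%.

The forecast said winter, with 28% for summer and 82% for winter, on the ground that “Target lags behind substrate loss”. My summer figure was lower and my winter figure higher.

The flasks gave winter, with summer at 26.6% and winter at 84.3%, crystals counted in target.

    substrate + free catalyst → free catalyst + open intermediate (k = 12.7 M⁻¹ min⁻¹)
    second catalyst + open intermediate ⇌ catalyst intermediate (K = 0.0800 M⁻¹, k = 3.24 M⁻¹ min⁻¹)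
    reagent + catalyst intermediate → second catalyst + target (k = 62.7 M⁻¹ min⁻¹)
    crystals ⇌ target, rate k4*(cs4 - [target]) while solid is left; crystals form when [target] > cs4 (solubility = 6.50 mM, k = 3.71 min⁻¹)

Summer's open intermediate, the real pool, stood at 29.0% at 80.0 min. Second catalyst at 27.9 mM moves summer's target by 5 points. The neighbour flask went further, with 0.034 M of second catalyst. Second catalyst takes open intermediate on, so I scaled k_L by 1.70 to 0.0300 min⁻¹, and target over pool with it, to 1.56. Substrate lost there was 55.6%, which split in that ratio gives target 33.9%. The neighbour flask gave 34.5%.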